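The numbers of this flask were chosen freely; the rest is arithmetic.

The pitfall is to read electrophile and free base, charged alike at 5.0 mM, as the two partners. The electrophile's partner is dissolved nucleophile, which comes across from the gas held at 1.1 mM.

electrophile 5.0 mM (fed, over 20 s); free base 5.00 mM; gas 1.1 mM (held); time 1.0 min

    acid set free + free base ⇌ salt of the base, settled at all times (K1 = 6.8 × 10⁵ /M)
    target → over-reaction product (k2 = 0.046 /s)
    electrophile + nucleophile → acid set free + target (k3 = 12 /M/s)
    nucleophile + acid set free ⇌ protonated nucleophile, settled at all times (K4 = 5.3 × 10⁶ /M)
    gas ⇌ nucleophile, rate k5*(csat - [nucleophile]) (k5 = 1.5 /s, csat = 1.1 mM)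

* part of the electrophile that has reacted at 1.0 min
* share of the unused nucleophile that is free and not bound as protonated nucleophile, at 1.0 min

- at the start none of nucleophile is dissolved
- run time (flask): 1.0 min

We write the balance of the nucleophile: the gas brings it in, while the electrophile and the acid set free take it away.

1. Dissolved nucleophile starts at none and stands no higher than saturation. The pull on the electrophile, the constant of step three times saturation, 0.0132 /s, is therefore a pseudo-first-order constant at its ceiling.

2. Upper bound. Fed evenly, the portions of electrophile have ages from 40.0 s to 60 s at the asked time. The share left is the mean of exp(−pull × age), so no more than 48.2% has reacted.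

3. Lower bound. Each nucleophile consumed frees one acid, which binds no more than one further nucleophile. We therefore reckon demand as no more than two times the constant of step three times full charge times saturation. The gas meets that with a shortfall below saturation of no more than 0.0880 mM, far less than saturation. Its filling time, 0.667 s, is far shorter than the feed.

4. After that filling the pull is at least 0.0121 /s, and the same mean, which counts the filling too at this pull, gives a lower bound of 45.4% reacted. We bracket no free share.

The forecast gives 47% reacted, which lies inside our bracket, and 41% free, which we have no bracket to hold against, and it rests on this: “dissolved nucleophile stays just below saturation”.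

The flask gives 46.7% reacted and 40.7% free.

The neighbouring flask holds 20 mM of free base. Neither the pull, 0.0132 /s, nor the shortfall, 0.0880 mM, contains free base, so the same reckoning gives the same bracket, 45.4% to 48.2%. That flask gives 47.0% reacted, with 1.07 mM of nucleophile dissolved. Its protonated nucleophile stands at 0.733 mM, against 1.55 mM in the first flask, and its free share at 59.3%.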